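**Retrosynthetic overview**

1. Numbering used: C1 (CH–OMe), C2 (bridgehead CH), C3 (CH2), C4 (CH–iPr), C5 (quaternary bridgehead), C6, C7 (CH2), C8 (C–CH3), C9 (ring-fusion CH), C10 (CH), C11 (C(CH3)OH), C12 (CHOH), C13 (CH2), C14 (CHBr), C15 (bridging CH2); ring A = C8, C9, C11–C14; ring B = C5–C10; ring C = C1, C2, C15, C5, C10; ring D = C2, C3, C4, C5, C15.
2. Ring A is finished last from a vinylogous ester inherited from a quinone: C14–Br by hydrogen-atom-transfer hydrogenation of a bromoalkene, C12–OH by hydroxyl-directed reduction, C11 by methyl addition.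
3. Ring C is made by radical one-carbon ring expansion (Dowd–Beckwith 1,2-acyl shift) of the cyclobutanone C1(=O)–C15–C5–C10: C2 is inserted between C1 and C15, turning a bicyclo[3.2.0]heptan-6-one into the bicyclo[2.2.1]heptan-2-one. The enabling feature is the C2 radical centre on cis-fused ring D, β to the C1 carbonyl through ring-fusion carbon C15, with the strained C1–C15 bond aligned with its p-orbital.
4. The four-membered ring and ring D come from one intramolecular ketene [2+2] cycloaddition across C5=C10 of ring B; C4 is set before that by catalytic asymmetric conjugate addition of a ring-B dienylboronate to an enal.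
5. Rings A and B come from an enantioselective quinone Diels–Alder reaction. Order of ring formation: A and B together, then D with the four-membered ring, then C by ring expansion.

Key step: step 14

Remark: β is the face of the C8 methyl group, α the opposite face. Assumption: the (R)-oxazaborolidinium catalyst (step 2) and the (S,S)-diene ligand (step 9) are taken to give the configurations drawn at C8 and C4; both centres are reagent-controlled, so the antipodal catalyst or ligand is used if the facial sense is the opposite.

**Route**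

Step 1
Reactants: 1 methyl vinyl ketone
Product: 2 2-(triisopropylsilyloxy)buta-1,3-diene
Conditions: iPr3SiOTf, Et3N, Et2O, 0 → 23 °C
Reagents that add atoms: triisopropylsilyl triflate, CC(C)[Si](C(C)C)(C(C)C)OS(=O)(=O)C(F)(F)F
Why: Soft enolisation and O-silylation of the methyl ketone (silyl enol ether formation) should give the 2-siloxydiene; no stereocentre is formed.

Step 2
Reactants: 3 2-methoxy-5-methyl-1,4-benzoquinone; 2 2-(triisopropylsilyloxy)buta-1,3-diene
Product: 4 cis-fused adduct, 2-methoxy-4a-methyl-7-(triisopropylsilyloxy)-4a,5,8,8a-tetrahydronaphthalene-1,4-dione (C8 methyl and C9–H both β)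
Conditions: (R)-oxazaborolidinium triflimide (from (R)-α,α-diphenylprolinol, o-tolylboroxine, Tf2NH; 20 mol%), CH2Cl2/PhMe, −78 °C
Reagents that add atoms: none
Why: Enantioselective quinone Diels–Alder reaction under chiral oxazaborolidinium catalysis: the methoxy-bearing double bond is a deactivated vinylogous ester, the catalyst binds the more basic C14 carbonyl so that the nucleophilic diene terminus (C10) bonds to C9, and endo addition to the unshielded quinone face sets C8 (with C9 cis).

Step 3
Reactants: 4 cis-fused adduct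
Product: 5 trans-fused dione (C8 methyl β, C9–H α)
Conditions: DBU (cat.), PhMe, 23 °C; crystallisation, mother liquor re-equilibrated
Reagents that add atoms: none
Why: Base-catalysed epimerisation at C9 (α to the C11 ketone) under thermodynamic control, as in the classical cis-to-trans isomerisation of the corresponding butadiene adduct, should give the trans ring fusion.

Step 4
Reactants: 5 trans-fused dione
Product: 6 C11 tertiary alcohol (C11–OH β, C11–CH3 α)
Conditions: MeLi, CeCl3, THF, −78 °C
Reagents that add atoms: methyllithium, [Li]C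
Why: Organocerium 1,2-addition is chemoselective for the C11 ketone (C14=O is a vinylogous ester, C5 is masked as silyl enol ether) and should occur from the α face, anti to the 1,3-related axial C8 methyl group.

Step 5
Reactants: 6 C11 tertiary alcohol
Product: 7 C11 tert-butyldimethylsilyl ether
Conditions: tBuMe2SiOTf, 2,6-lutidine, CH2Cl2, 0 → 23 °C
Reagents that add atoms: tert-butyldimethylsilyl triflate, CC(C)(C)[Si](C)(C)OS(=O)(=O)C(F)(F)F
Why: Silyl ether protection of the hindered tertiary alcohol with the reactive silyl triflate; no stereocentre is touched.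

Step 6
Reactants: 7 C11 silyl ether
Product: 8 bicyclic enone (C5 ketone, C6=C7)
Conditions: Pd(OAc)2 (1.1 equiv), MeCN, 40 °C
Reagents that add atoms: none
Why: Saegusa–Ito oxidation of the regiodefined silyl enol ether (C5=C6) places the new double bond at C6=C7 by β-hydride elimination from C7.

Step 7
Reactants: 8 bicyclic enone
Product: 9 dienyl triflate (C5–OTf, C5=C10, C6=C7)
Conditions: KN(SiMe3)2, THF, −78 °C; PhNTf2
Reagents that add atoms: N-phenyl-bis(trifluoromethanesulfonimide), O=S(=O)(N(c1ccccc1)S(=O)(=O)C(F)(F)F)C(F)(F)F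
Why: Kinetic α′-deprotonation at C10 (the γ-position C8 is quaternary and the vinylogous ester has no enolisable hydrogen) followed by O-triflation gives the cross-conjugated enol triflate regiospecifically.

Step 8
Reactants: 9 dienyl triflate
Product: 10 dienyl pinacol boronate (Bpin on C5)
Conditions: B2pin2, PdCl2(dppf) (5 mol%), KOAc, dioxane, 80 °C
Reagents that add atoms: bis(pinacolato)diboron, CC1(C)OB(OC1(C)C)B1OC(C)(C)C(C)(C)O1
Why: Miyaura borylation of an alkenyl triflate; the ring-A carbonyl and silyl ether are inert.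

Step 9
Reactants: 10 dienyl pinacol boronate; 11 (E)-4-methylpent-2-enal
Product: 12 aldehyde C5–C4H(iPr)–C3H2–C2HO with (S)-configured C4
Conditions: [RhCl(C2H4)2]2 (3 mol%), (S,S)-2,5-diphenylbicyclo[2.2.2]octa-2,5-diene (7 mol%), KOH (aq., 0.2 equiv), dioxane/H2O, 30 °C
Reagents that add atoms: none
Why: Rhodium-catalysed asymmetric 1,4-addition of an alkenylboron reagent to an enal (Hayashi–Miyaura reaction) with a chiral diene ligand should form the C5–C4 bond; C4 is set by the catalyst, remote from the substrate stereocentres.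

Step 10
Reactants: 12 aldehyde; 13 ethoxyacetylene
Product: 15 triethylsilyl ether of the C2 carbinol bearing the 1-ethoxyalkyne (both C2 epimers), via lithium propargylic alkoxide 14 (not isolated)
Conditions: 13, nBuLi, THF, −78 °C; 12; then Et3SiCl, −78 → 0 °C
Reagents that add atoms: chlorotriethylsilane, CC[Si](Cl)(CC)CC
Why: Acetylide 1,2-addition to the aldehyde (far more electrophilic than the vinylogous ester carbonyl) and in situ O-silylation; the C2 configuration is irrelevant because C2 becomes a radical centre in step 14.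

Step 11
Reactants: 15 ynol ether
Product: 17 tetracyclic cyclobutanone (C1(=O)–C15–C5–C10 ring cis-fused to ring D and to ring B, C6=C7 retained, C2–OSiEt3), via aldoketene 16 (not isolated)
Conditions: PhMe (0.01 M), 120 °C, sealed tube
Reagents that add atoms: none
Why: Thermal retro-ene loss of ethene from the 1-ethoxyalkyne gives the aldoketene, which should undergo intramolecular ketene–alkene [2+2] cycloaddition through the three-atom tether to the bicyclo[3.2.0]heptan-6-one: C1 bonds to the diene terminus C10 and C15 to the more substituted C5, on the α face anti to the C8 methyl and C11 silyloxy groups, setting C5, C10 and C15.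

Step 12
Reactants: 17 tetracyclic cyclobutanone
Product: 19 C2 alcohol with saturated ring B, via saturated triethylsilyl ether 18 (not isolated)
Conditions: H2 (3 atm), 10% Pd/C, MeOH, 23 °C
Reagents that add atoms: none
Why: Catalytic hydrogenation of the cis-disubstituted C6=C7 alkene (no stereocentre formed) with concomitant Pd/C-mediated methanolysis of the secondary triethylsilyl ether; the tertiary silyl ether and the vinylogous ester should survive.

Step 13
Reactants: 19 C2 alcohol
Product: 20 C2 O-phenyl thionocarbonate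
Conditions: PhOC(S)Cl, pyridine, DMAP (cat.), CH2Cl2, 0 → 23 °C
Reagents that add atoms: O-phenyl chlorothionoformate, S=C(Cl)Oc1ccccc1
Why: Thioacylation of the only free (secondary) alcohol gives the Barton–McCombie radical precursor.

Step 14
Reactants: 20 C2 O-phenyl thionocarbonate
Product: 21 norbornanone (C1 ketone, C15 methylene bridge, C4 isopropyl endo, C9 exo on C10)
Conditions: (Me3Si)3SiH (syringe pump), AIBN (cat.), PhMe, 90 °C, 0.005 M
Reagents that add atoms: none
Why: Silyl radical attack on the thionocarbonate gives the secondary C2 radical of ring D, which adds 3-exo-trig to the cyclobutanone carbonyl C1 (the cis ring fusion holds its p-orbital nearly parallel to the C15–C1 bond) to give a bicyclo[2.1.0]pentan-1-oxyl radical; β-scission of the central C1–C15 bond, driven by loss of four-ring strain and re-formation of C=O, gives the C15 (7-norbornyl) radical, which is reduced by the silane. The closest known reaction type is the Dowd–Beckwith one-carbon ring expansion (radical 1,2-acyl migration) of β-keto alkyl radicals, which includes fused cyclobutanones. Ring C (C1–C2–C15–C5–C10) is closed by this 3-exo-trig attack and fragmentation, so the cyclobutanone C1–C10–C5–C15 gains C2 between C1 and C15 and ring D becomes the second five-membered ring of the bicyclo[2.2.1]heptane. The only stereocentre formed, bridgehead C2, is dictated by the bicyclic framework (C1 can reach C2 only on the face that already carries C15), so both C2 epimers of 20 converge, while C4, C5 and C10 are untouched. The step needs the rearrangement to outrun direct hydrogen transfer to the C2 radical and scission to a ring-opened acyl radical; the slow hydrogen donor kept at low stationary concentration and the strain of the cyclobutanone should secure this, and the regiochemistry is fixed by connectivity because C2 is attached to C15 and only C1–C15 cleavage gives a strain-relieved ketone.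

Step 15
Reactants: 21 norbornanone
Product: 22 endo C1 alcohol (C1–H exo)
Conditions: NaBH4, MeOH/CH2Cl2, −20 °C
Reagents that add atoms: none
Why: Hydride reduction of the norbornan-2-one from the exo face: the developing alkoxide fits only the endo position because the exo site is compressed by the peri C11 methyl group, so the endo alcohol should result, and the vinylogous ester carbonyl is not reduced under these conditions.

Step 16
Reactants: 22 endo C1 alcohol
Product: 23 C1 endo methyl ether
Conditions: NaH, MeI, THF/DMF, 0 → 23 °C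
Reagents that add atoms: iodomethane, CI
Why: Williamson ether synthesis on the only free hydroxyl; the C1 configuration is retained.

Step 17
Reactants: 23 C1 endo methyl ether
Product: 24 β-bromo enone (C14(Br)=C13–C12(=O), C11 silyl ether)
Conditions: (COBr)2, DMF (cat.), 2,6-di-tert-butylpyridine, CH2Cl2, 0 → 23 °C
Reagents that add atoms: oxalyl bromide, O=C(Br)C(=O)Br
Why: Vilsmeier-type activation of the vinylogous ester carbonyl oxygen, bromide addition at C14 with loss of the activated oxygen, and O-demethylation of the resulting oxocarbenium ion (the known conversion of 3-alkoxyenones into transposed β-haloenones) should place bromine on C14 and the ketone on C12.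

Step 18
Reactants: 24 β-bromo enone
Product: 25 C11 hydroxy β-bromo enone
Conditions: HF (48% aq.), MeCN, 0 → 23 °C
Reagents that add atoms: none
Why: Fluoride-mediated silyl ether cleavage frees the C11 hydroxyl that directs the next step.

Step 19
Reactants: 25 C11 hydroxy β-bromo enone
Product: 26 C11,C12 anti-diol with C13=C14–Br (C12–OH α)
Conditions: Me4NBH(OAc)3, AcOH/MeCN, −20 °C
Reagents that add atoms: none
Why: Hydroxyl-directed (Evans–Saksena) reduction: intramolecular hydride delivery from the boron bound to the β C11 oxygen should give the C12 α alcohol, anti to C11–OH.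

Step 20
Reactants: 26 anti-diol bromoalkene
Product: 27 target
Conditions: Mn(dpm)3 (10 mol%; dpm = dipivaloylmethanate), PhSiH3, tBuOOH, iPrOH, 23 °C
Reagents that add atoms: none
Why: Metal-hydride hydrogen-atom-transfer (Mukaiyama-type) hydrogenation of a bromoalkene, which retains the halogen: H adds to C13, and the α-bromo C14 radical should take up hydrogen axially from the α face (anti to the axial C8 methyl), placing bromine equatorial and β, which is also the thermodynamically preferred epimer.

**Compound list**

1 | methyl vinyl ketone | CC(=O)C=C | starting material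
2 | 2-(triisopropylsilyloxy)buta-1,3-diene | C=CC(=C)O[Si](C(C)C)(C(C)C)C(C)C | intermediate
3 | 2-methoxy-5-methyl-1,4-benzoquinone | COC1=CC(=O)C(C)=CC1=O | starting material
4 | cis-fused Diels–Alder adduct (C8 methyl β, C9–H β) | CC(C)[Si](C(C)C)(C(C)C)OC1=CC[C@]2(C)C(=O)C=C(OC)C(=O)[C@@H]2C1 | intermediate
5 | trans-fused dione (C8 methyl β, C9–H α) | CC(C)[Si](C(C)C)(C(C)C)OC1=CC[C@]2(C)C(=O)C=C(OC)C(=O)[C@H]2C1 | intermediate
6 | C11 tertiary alcohol (OH β, CH3 α) | CC(C)[Si](C(C)C)(C(C)C)OC1=CC[C@]2(C)C(=O)C=C(OC)[C@@](C)(O)[C@H]2C1 | intermediate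
7 | C11 tert-butyldimethylsilyl ether | CC(C)[Si](C(C)C)(C(C)C)OC1=CC[C@]2(C)C(=O)C=C(OC)[C@@](C)(O[Si](C)(C)C(C)(C)C)[C@H]2C1 | intermediate
8 | bicyclic enone (C5=O, C6=C7) | O=C1C[C@@H]2[C@](C)(O[Si](C)(C)C(C)(C)C)C(OC)=CC(=O)[C@@]2(C)C=C1 | intermediate
9 | dienyl triflate (C5–OTf) | O=S(=O)(OC1=C[C@@H]2[C@](C)(O[Si](C)(C)C(C)(C)C)C(OC)=CC(=O)[C@@]2(C)C=C1)C(F)(F)F | intermediate
10 | dienyl pinacol boronate (C5–Bpin) | CC1(C)OB(OC1(C)C)C2=C[C@@H]3[C@](C)(O[Si](C)(C)C(C)(C)C)C(OC)=CC(=O)[C@@]3(C)C=C2 | intermediate
11 | (E)-4-methylpent-2-enal | CC(C)/C=C/C=O | starting material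
12 | aldehyde with (S)-C4 bearing isopropyl | O=CC[C@@H](C(C)C)C1=C[C@@H]2[C@](C)(O[Si](C)(C)C(C)(C)C)C(OC)=CC(=O)[C@@]2(C)C=C1 | intermediate
13 | ethoxyacetylene | CCOC#C | starting material
14 | lithium propargylic alkoxide (C2 epimers) | [Li+].[O-]C(C#COCC)C[C@@H](C(C)C)C1=C[C@@H]2[C@](C)(O[Si](C)(C)C(C)(C)C)C(OC)=CC(=O)[C@@]2(C)C=C1 | intermediate (not isolated)
15 | C2 triethylsilyl ether bearing the 1-ethoxyalkyne (C2 epimers) | CCOC#CC(O[Si](CC)(CC)CC)C[C@@H](C(C)C)C1=C[C@@H]2[C@](C)(O[Si](C)(C)C(C)(C)C)C(OC)=CC(=O)[C@@]2(C)C=C1 | intermediate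
16 | aldoketene | O=C=CC(O[Si](CC)(CC)CC)C[C@@H](C(C)C)C1=C[C@@H]2[C@](C)(O[Si](C)(C)C(C)(C)C)C(OC)=CC(=O)[C@@]2(C)C=C1 | intermediate (not isolated)
17 | tetracyclic cyclobutanone with C6=C7 and C2–OSiEt3 (C2 epimers) | O=C1[C@H]2C(O[Si](CC)(CC)CC)C[C@@H](C(C)C)[C@]23C=C[C@@]4(C)[C@H]([C@H]13)[C@](C)(O[Si](C)(C)C(C)(C)C)C(OC)=CC4=O | intermediate
18 | ring-B-saturated triethylsilyl ether | O=C1[C@H]2C(O[Si](CC)(CC)CC)C[C@@H](C(C)C)[C@]23CC[C@@]4(C)[C@H]([C@H]13)[C@](C)(O[Si](C)(C)C(C)(C)C)C(OC)=CC4=O | intermediate (not isolated)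
19 | C2 alcohol (C2 epimers) | O=C1[C@H]2C(O)C[C@@H](C(C)C)[C@]23CC[C@@]4(C)[C@H]([C@H]13)[C@](C)(O[Si](C)(C)C(C)(C)C)C(OC)=CC4=O | intermediate
20 | C2 O-phenyl thionocarbonate (C2 epimers) | O=C1[C@H]2C(OC(=S)Oc5ccccc5)C[C@@H](C(C)C)[C@]23CC[C@@]4(C)[C@H]([C@H]13)[C@](C)(O[Si](C)(C)C(C)(C)C)C(OC)=CC4=O | intermediate
21 | norbornanone (C1 ketone) | O=C1[C@H]2C[C@@H](C(C)C)[C@]3(CC[C@@]4(C)[C@H]([C@H]13)[C@](C)(O[Si](C)(C)C(C)(C)C)C(OC)=CC4=O)C2 | intermediate
22 | endo C1 alcohol | O[C@H]1[C@H]2C[C@@H](C(C)C)[C@]3(CC[C@@]4(C)[C@H]([C@H]13)[C@](C)(O[Si](C)(C)C(C)(C)C)C(OC)=CC4=O)C2 | intermediate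
23 | C1 endo methyl ether | CO[C@H]1[C@H]2C[C@@H](C(C)C)[C@]3(CC[C@@]4(C)[C@H]([C@H]13)[C@](C)(O[Si](C)(C)C(C)(C)C)C(OC)=CC4=O)C2 | intermediate
24 | β-bromo enone, C11 silyl ether | CO[C@H]1[C@H]2C[C@@H](C(C)C)[C@]3(CC[C@@]4(C)[C@H]([C@H]13)[C@](C)(O[Si](C)(C)C(C)(C)C)C(=O)C=C4Br)C2 | intermediate
25 | C11 hydroxy β-bromo enone | CO[C@H]1[C@H]2C[C@@H](C(C)C)[C@]3(CC[C@@]4(C)[C@H]([C@H]13)[C@](C)(O)C(=O)C=C4Br)C2 | intermediate
26 | anti-diol bromoalkene | CO[C@H]1[C@H]2C[C@@H](C(C)C)[C@]3(CC[C@@]4(C)[C@H]([C@H]13)[C@](C)(O)[C@@H](O)C=C4Br)C2 | intermediate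
27 | target | CO[C@H]1[C@H]2C[C@@H](C(C)C)[C@]3(CC[C@@]4(C)[C@H]([C@H]13)[C@](C)(O)[C@@H](O)C[C@@H]4Br)C2 | target

**Step count**

Total step count: 20. Longest linear sequence: 20 steps (1 → 27); compounds 3, 11 and 13 are bought.

**Steps most likely to fail**

Step 14. Hydrogen transfer to the C2 radical may be faster than the acyl shift (plain deoxygenation), or the radical may fragment to a ring-opened acyl radical. The fallback separates rearrangement from reduction and sets out from 19. Appel iodination (PPh3, I2, imidazole) should give the C2 iodide F1. Iodine-atom-transfer isomerisation under non-reducing conditions ((Bu3Sn)2 cat., hν, PhH) lets the C2 radical rearrange with no hydrogen donor present and should give the C15-iodo norbornanone F2. Reductive removal of iodine ((Me3Si)3SiH, AIBN) returns to the route at 21.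

Step 9. Protodeboronation of the hindered dienylboronate, 1,2-addition to the aldehyde, or weak catalyst control at C4 may intervene. The fallback sets out from 10 and forms the C5–C4 bond by allylic substitution instead. Copper-catalysed enantioselective SN2′ substitution of (E)-4-methylpent-2-en-1-yl diethyl phosphate with 10 (CuCl, chiral imidazolinium salt, NaOMe, THF) should give the C4 vinyl compound F3. Hydroboration–oxidation of the terminal alkene (9-BBN; NaBO3) should give the primary alcohol F4, and Dess–Martin oxidation returns to the route at 12.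

Step 11. Facial selectivity of the cycloaddition may be insufficient, or the ketene may oligomerise or the diene may isomerise at the temperature the retro-ene step needs. The fallback sets out from 12 and uses a more electrophilic keteniminium ion at lower temperature. Aldol addition of the lithium enolate of N,N-dimethylacetamide and in situ silylation (Et3SiCl) should give the β-silyloxy amide F5. Tf2O and 2,4,6-collidine in (CH2Cl)2 at 80 °C should convert F5 by intramolecular keteniminium–alkene [2+2] cycloaddition into the cyclobutaniminium triflate F6. Hydrolysis with aqueous NaHCO3 returns to the route at 17.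

**Further compounds**

F1 | step 14 | C2 iodide of the tetracyclic cyclobutanone (C2 epimers) | O=C1[C@H]2C(I)C[C@@H](C(C)C)[C@]23CC[C@@]4(C)[C@H]([C@H]13)[C@](C)(O[Si](C)(C)C(C)(C)C)C(OC)=CC4=O
F2 | step 14 | C15-iodo norbornanone (C15 epimers) | O=C1[C@H]2C[C@@H](C(C)C)[C@]3(CC[C@@]4(C)[C@H]([C@H]13)[C@](C)(O[Si](C)(C)C(C)(C)C)C(OC)=CC4=O)C2I
F3 | step 9 | C4 vinyl compound (C5–C4H(iPr)–CH=CH2) | C=C[C@@H](C(C)C)C1=C[C@@H]2[C@](C)(O[Si](C)(C)C(C)(C)C)C(OC)=CC(=O)[C@@]2(C)C=C1
F4 | step 9 | primary alcohol (C5–C4H(iPr)–CH2–CH2OH) | OCC[C@@H](C(C)C)C1=C[C@@H]2[C@](C)(O[Si](C)(C)C(C)(C)C)C(OC)=CC(=O)[C@@]2(C)C=C1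
F5 | step 11 | β-triethylsilyloxy N,N-dimethylamide (C2 epimers) | CN(C)C(=O)CC(O[Si](CC)(CC)CC)C[C@@H](C(C)C)C1=C[C@@H]2[C@](C)(O[Si](C)(C)C(C)(C)C)C(OC)=CC(=O)[C@@]2(C)C=C1
F6 | step 11 | cyclobutaniminium triflate (C2 epimers) | C[N+](C)=C1[C@H]2C(O[Si](CC)(CC)CC)C[C@@H](C(C)C)[C@]23C=C[C@@]4(C)[C@H]([C@H]13)[C@](C)(O[Si](C)(C)C(C)(C)C)C(OC)=CC4=O.[O-]S(=O)(=O)C(F)(F)F
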